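**Retrosynthetic overview**

- The target is reached by selective acylation of the primary allylic hydroxyl of the 3,15-diol with (S)-3-methylpentanoic acid. The diol comes from a bicyclic cross-conjugated dienone by ring A adjustment: saturation of C1=C2, reductive methylation at C4 with protonation at C5, and an axial alcohol at C3.
- Key disconnection: ring B of the dienone is built on a flat phenol with a geraniol-derived vinylic iodide. C7–C8 forms by carbopalladation of a styrene unit, and C9–C10 by attack of the phenol para carbon on the migrated C7–C8–C9 π-allylpalladium, with loss of aromaticity.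
- Enabling feature: in ring A the C3 oxygen is para to the methyl-bearing quaternary C10, and C4 carries a methyl group. Ring A is therefore a dearomatized 2,4-dimethylphenol whose nucleophilic para carbon is C10, and C7=C8(CH3)–C9 of ring B is an allyl unit one carbon away from the aryl carbon C5.
- The vinylphenol comes from 2-bromo-1,3-dimethylbenzene (nitration, reduction, diazonium hydrolysis, vinylation). The vinylic iodide comes from geraniol, which supplies C11–C16 and the E olefin (silylation, epoxidation, oxidative cleavage, iodo-ylide olefination).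
- Ring order: ring A is bought as an arene and ring B is closed in the key step. Stereocentres follow in the order C9 and C10 (key step), C5 (dissolving metal), C3 (hydride); the acid stereocentre is bought.

Key step: step 9

Remark: atom numbers in the text are labdane numbers of the target (C1–C10 decalin with OH on C3, C11–C16 side chain, C17 on C8, C20 on C10); the sense of induction of the chiral ligand in step 9 is to be settled by experiment; catalyst-bound organometallic species are described in the Why lines and carry no numbers.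

**Route**

Step 1
Reactants: 1 2-bromo-1,3-dimethylbenzene
Product: 2 2-bromo-1,3-dimethyl-4-nitrobenzene
Conditions: HNO3 (1.05 equiv), H2SO4, 0 °C
Reagents that add atoms: nitric acid O[N+](=O)[O-]
Why: Electrophilic aromatic nitration should go to C4, which is ortho to one methyl group and para to the other, whereas C5 is only para to the deactivating bromine.

Step 2
Reactants: 2 2-bromo-1,3-dimethyl-4-nitrobenzene
Product: 3 3-bromo-2,4-dimethylaniline
Conditions: H2 (1 atm), Pt/C (5 %, sulfided), EtOAc, rt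
Reagents that add atoms: none
Why: Heterogeneous catalytic hydrogenation over sulfided platinum reduces the nitro group to the amine without hydrogenolysis of the aryl C–Br bond.

Step 3
Reactants: 3 3-bromo-2,4-dimethylaniline
Product: 5 3-bromo-2,4-dimethylphenol, via diazonium hydrogen sulfate 4 (not isolated)
Conditions: NaNO2 (1.05 equiv), 25 % aq. H2SO4, 0 °C; then added to refluxing 40 % aq. H2SO4
Reagents that add atoms: water O; sodium nitrite [Na+].[O-]N=O (its nitrogen stays only in 4)
Why: Diazotization of the aniline followed by thermal hydrolysis of the diazonium ion (phenol synthesis by way of the diazonium salt) replaces NH2 by OH, while bromine and the methyl groups are inert to hot dilute acid.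

Step 4
Reactants: 5 3-bromo-2,4-dimethylphenol
Product: 6 3-ethenyl-2,4-dimethylphenol
Conditions: 2-ethenyl-4,4,5,5-tetramethyl-1,3,2-dioxaborolane (1.5 equiv), Pd(OAc)2 (2 mol %), SPhos (4 mol %), K3PO4 (3 equiv), toluene/H2O 10:1, 90 °C
Reagents that add atoms: 2-ethenyl-4,4,5,5-tetramethyl-1,3,2-dioxaborolane C=CB1OC(C)(C)C(C)(C)O1
Why: Suzuki–Miyaura coupling, in which the bulky electron-rich biarylphosphine lets zerovalent palladium insert into the doubly ortho-substituted C–Br bond and the free phenol is carried as its phenoxide.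

Step 5
Reactants: 7 geraniol
Product: 8 tert-butyl{[(2E)-3,7-dimethylocta-2,6-dien-1-yl]oxy}dimethylsilane
Conditions: TBSCl (1.1 equiv), imidazole (2 equiv), CH2Cl2, 0 °C → rt
Reagents that add atoms: tert-butyldimethylsilyl chloride CC(C)(C)[Si](C)(C)Cl
Why: Imidazole-promoted silylation of a primary alcohol; a silyl ether is chosen because, unlike an allylic ester, it is not ionized by zerovalent palladium in step 9.

Step 6
Reactants: 8 tert-butyl{[(2E)-3,7-dimethylocta-2,6-dien-1-yl]oxy}dimethylsilane
Product: 9 tert-butyl{[(2E)-5-(3,3-dimethyloxiran-2-yl)-3-methylpent-2-en-1-yl]oxy}dimethylsilane (racemic at the oxirane CH)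
Conditions: mCPBA (1.05 equiv), CH2Cl2, −20 → 0 °C
Reagents that add atoms: 3-chloroperbenzoic acid OOC(=O)c1cccc(Cl)c1
Why: Prilezhaev epoxidation, in which the peracid should prefer the more electron-rich distal trisubstituted double bond over the one deactivated inductively by the allylic oxygen; the new stereocentre is lost in step 7.

Step 7
Reactants: 9 tert-butyl{[(2E)-5-(3,3-dimethyloxiran-2-yl)-3-methylpent-2-en-1-yl]oxy}dimethylsilane
Product: 10 (4E)-6-{[tert-butyl(dimethyl)silyl]oxy}-4-methylhex-4-enal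
Conditions: H5IO6 (1.1 equiv), THF/Et2O, 0 °C, 30 min
Reagents that add atoms: none
Why: Periodic acid opens the oxirane at its tertiary carbon and cleaves the resulting glycol (Malaprade-type cleavage) to the aldehyde and acetone, so the aldehyde oxygen is the former oxirane oxygen, and the E olefin and silyl ether should survive the short cold exposure.

Step 8
Reactants: 10 (4E)-6-{[tert-butyl(dimethyl)silyl]oxy}-4-methylhex-4-enal
Product: 11 tert-butyl{[(2E,6Z)-7-iodo-3-methylocta-2,6-dien-1-yl]oxy}dimethylsilane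
Conditions: EtPPh3I, n-BuLi, THF, 0 °C; iodine, −78 °C; NaN(SiMe3)2, −78 °C; then 10, −78 → −20 °C
Reagents that add atoms: ethyltriphenylphosphonium iodide CC[P+](c1ccccc1)(c1ccccc1)c1ccccc1.[I-]; iodine [I][I]
Why: Wittig olefination with the α-iodo ylide Ph3P=C(I)CH3 (Stork–Zhao-type iodo-olefination) gives (Z)-2-iodoalk-2-enes from aliphatic aldehydes, and the new olefin geometry is not critical because the π-allyl of step 9 equilibrates.

Step 9
Reactants: 6 3-ethenyl-2,4-dimethylphenol; 11 tert-butyl{[(2E,6Z)-7-iodo-3-methylocta-2,6-dien-1-yl]oxy}dimethylsilane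
Product: 12 (4aS,5R)-5-[(3E)-5-{[tert-butyl(dimethyl)silyl]oxy}-3-methylpent-3-en-1-yl]-1,4a,6-trimethyl-5,8-dihydronaphthalen-2(4aH)-one
Conditions: Pd2(dba)3 (2.5 mol %), t-BuPHOX (6 mol %, whichever enantiomer gives (4aS,5R)-12), K2CO3 (1.5 equiv), 1,4-dioxane, 70 °C, argon
Reagents that add atoms: none
Why: Proposed new method: zerovalent palladium inserts into the C–I bond of 11, the vinylpalladium adds across the styrene double bond of 6 (new C7–C8 bond), and β-hydride elimination with re-addition of Pd–H moves the metal to C7 and gives the C7–C8–C9 π-allyl complex, whose C9 terminus is attacked anti to palladium by the para carbon C10 of the potassium phenoxide (new C9–C10 bond, loss of aromaticity, 2,5-cyclohexadienone). The closest known reaction types are the Heck-type coupling of vinylic halides with alkenes that ends by nucleophilic capture of the migrated π-allylpalladium (Larock annulation of vinylic halides with olefinic nucleophiles) and the palladium-catalysed intramolecular allylic dearomatization of para-substituted phenols; their merger, with the arene itself as the carbon nucleophile, is new. Ring B closes in a six-membered mode of the tetralin-forming Friedel–Crafts kind (arene carbon ortho to the tether onto the distal allyl terminus, endo with respect to the allyl unit), which puts C7=C8 into the ring and needs the C6 substituent anti on the allyl, a geometry reached by π–σ–π isomerization and made accessible by the C8 methyl group. C10 is set by the face of the flat phenoxide that is alkylated, which the chiral P,N ligand on palladium has to choose, and C9 follows from the allyl geometry because only the isomer with the C11 chain syn can cyclize (the anti position points into ring A), which places C11 anti to C5 and cis to the C10 methyl group as in the target. The step needs attack at C10 and not at the other ortho-to-tether carbon C4 or at oxygen: oxygen and C2 are out of reach, O-allylation between molecules is reversible under palladium, and C10 has the larger HOMO coefficient of the phenoxide, is not flanked by the solvated O–K group and leads to the more stable cross-conjugated dienone. The mild heterogeneous carbonate base is chosen so that the doubly activated C6–H bonds of 12 are not deprotonated.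

Step 10
Reactants: 12 (4aS,5R)-5-[(3E)-5-{[tert-butyl(dimethyl)silyl]oxy}-3-methylpent-3-en-1-yl]-1,4a,6-trimethyl-5,8-dihydronaphthalen-2(4aH)-one
Product: 13 (4aS,5R)-5-[(3E)-5-{[tert-butyl(dimethyl)silyl]oxy}-3-methylpent-3-en-1-yl]-1,4a,6-trimethyl-4,4a,5,8-tetrahydronaphthalen-2(3H)-one
Conditions: H2 (1 atm), RhCl(PPh3)3 (5 mol %), benzene/EtOH 1:1, rt
Reagents that add atoms: none
Why: Homogeneous hydrogenation with RhCl(PPh3)3, which in cross-conjugated 1,4-dien-3-ones (steroid precedent) saturates only the disubstituted C1=C2 bond and leaves tetra- and trisubstituted olefins alone; no stereocentre is formed.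

Step 11
Reactants: 13 (4aS,5R)-5-[(3E)-5-{[tert-butyl(dimethyl)silyl]oxy}-3-methylpent-3-en-1-yl]-1,4a,6-trimethyl-4,4a,5,8-tetrahydronaphthalen-2(3H)-one
Product: 15 (4aS,5R,8aS)-5-[(3E)-5-{[tert-butyl(dimethyl)silyl]oxy}-3-methylpent-3-en-1-yl]-1,1,4a,6-tetramethyl-3,4,4a,5,8,8a-hexahydronaphthalen-2(1H)-one, via lithium enolate 14 (not isolated)
Conditions: Li (2.2 equiv), NH3(l)/THF, t-BuOH (1.0 equiv), −78 °C; then MeI (5 equiv), −78 → −33 °C
Reagents that add atoms: iodomethane IC
Why: Dissolving-metal (Birch-type) reduction of the enone and regiospecific C-methylation of the resulting lithium enolate (Stork reductive alkylation), in which protonation of the C5 carbanion anti to the angular methyl group sets the trans ring fusion and the isolated olefins are not reduced.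

Step 12
Reactants: 15 (4aS,5R,8aS)-5-[(3E)-5-{[tert-butyl(dimethyl)silyl]oxy}-3-methylpent-3-en-1-yl]-1,1,4a,6-tetramethyl-3,4,4a,5,8,8a-hexahydronaphthalen-2(1H)-one
Product: 16 (2S,4aS,5R,8aS)-5-[(3E)-5-{[tert-butyl(dimethyl)silyl]oxy}-3-methylpent-3-en-1-yl]-1,1,4a,6-tetramethyl-1,2,3,4,4a,5,8,8a-octahydronaphthalen-2-ol
Conditions: LiBH(s-Bu)3 (L-Selectride, 1.5 equiv), THF, −78 → −20 °C; aqueous work-up
Reagents that add atoms: none
Why: Reduction of the hindered cyclohexanone with a bulky trialkylborohydride, which delivers hydride along the equatorial trajectory and so should give the axial C3 alcohol (cis to H5, trans to the C10 methyl), as is usual for 4,4-dimethyl-3-oxo terpenoids.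

Step 13
Reactants: 16 (2S,4aS,5R,8aS)-5-[(3E)-5-{[tert-butyl(dimethyl)silyl]oxy}-3-methylpent-3-en-1-yl]-1,1,4a,6-tetramethyl-1,2,3,4,4a,5,8,8a-octahydronaphthalen-2-ol
Product: 17 (2S,4aS,5R,8aS)-5-[(3E)-5-hydroxy-3-methylpent-3-en-1-yl]-1,1,4a,6-tetramethyl-1,2,3,4,4a,5,8,8a-octahydronaphthalen-2-ol
Conditions: Bu4NF (1.2 equiv), THF, 0 °C → rt
Reagents that add atoms: none
Why: Fluoride-induced desilylation, driven by the strong Si–F bond, frees the primary allylic alcohol without touching the olefins or the secondary alcohol.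

Step 14
Reactants: 17 (2S,4aS,5R,8aS)-5-[(3E)-5-hydroxy-3-methylpent-3-en-1-yl]-1,1,4a,6-tetramethyl-1,2,3,4,4a,5,8,8a-octahydronaphthalen-2-ol; 18 (3S)-3-methylpentanoic acid
Product: 20 (2E)-5-[(1R,4aS,6S,8aS)-6-hydroxy-2,5,5,8a-tetramethyl-1,4,4a,5,6,7,8,8a-octahydronaphthalen-1-yl]-3-methylpent-2-en-1-yl (3S)-3-methylpentanoate, via O-acylisourea 19 (not isolated)
Conditions: dicyclohexylcarbodiimide (1.1 equiv), DMAP (0.1 equiv), CH2Cl2, −20 → 0 °C
Reagents that add atoms: none
Why: Steglich esterification (carbodiimide activation, acyl transfer by DMAP) should acylate only the primary allylic hydroxyl, because the axial C3 hydroxyl next to the quaternary C4 is far more hindered, and the β-stereocentre of 18 cannot epimerize.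

**Compound list**

1 | 2-bromo-1,3-dimethylbenzene | Cc1cccc(C)c1Br | starting material
2 | 2-bromo-1,3-dimethyl-4-nitrobenzene | Cc1ccc([N+](=O)[O-])c(C)c1Br | intermediate
3 | 3-bromo-2,4-dimethylaniline | Cc1ccc(N)c(C)c1Br | intermediate
4 | 3-bromo-2,4-dimethylbenzenediazonium hydrogen sulfate (not isolated) | Cc1ccc([N+]#N)c(C)c1Br.OS(=O)(=O)[O-] | intermediate
5 | 3-bromo-2,4-dimethylphenol | Cc1ccc(O)c(C)c1Br | intermediate
6 | 3-ethenyl-2,4-dimethylphenol | Cc1ccc(O)c(C)c1C=C | intermediate
7 | geraniol, (2E)-3,7-dimethylocta-2,6-dien-1-ol | CC(C)=CCC/C(C)=C/CO | starting material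
8 | tert-butyl{[(2E)-3,7-dimethylocta-2,6-dien-1-yl]oxy}dimethylsilane | CC(C)=CCC/C(C)=C/CO[Si](C)(C)C(C)(C)C | intermediate
9 | tert-butyl{[(2E)-5-(3,3-dimethyloxiran-2-yl)-3-methylpent-2-en-1-yl]oxy}dimethylsilane (racemic at the oxirane CH) | CC1(C)OC1CC/C(C)=C/CO[Si](C)(C)C(C)(C)C | intermediate
10 | (4E)-6-{[tert-butyl(dimethyl)silyl]oxy}-4-methylhex-4-enal | O=CCC/C(C)=C/CO[Si](C)(C)C(C)(C)C | intermediate
11 | tert-butyl{[(2E,6Z)-7-iodo-3-methylocta-2,6-dien-1-yl]oxy}dimethylsilane | C/C(I)=C/CC/C(C)=C/CO[Si](C)(C)C(C)(C)C | intermediate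
12 | (4aS,5R)-5-[(3E)-5-{[tert-butyl(dimethyl)silyl]oxy}-3-methylpent-3-en-1-yl]-1,4a,6-trimethyl-5,8-dihydronaphthalen-2(4aH)-one | CC(C)(C)[Si](C)(C)OC/C=C(\C)CC[C@@H]1C(C)=CCC2=C(C)C(=O)C=C[C@@]12C | intermediate
13 | (4aS,5R)-5-[(3E)-5-{[tert-butyl(dimethyl)silyl]oxy}-3-methylpent-3-en-1-yl]-1,4a,6-trimethyl-4,4a,5,8-tetrahydronaphthalen-2(3H)-one | CC(C)(C)[Si](C)(C)OC/C=C(\C)CC[C@@H]1C(C)=CCC2=C(C)C(=O)CC[C@@]12C | intermediate
14 | lithium (4aS,5R,8aS)-5-[(3E)-5-{[tert-butyl(dimethyl)silyl]oxy}-3-methylpent-3-en-1-yl]-1,4a,6-trimethyl-3,4,4a,5,8,8a-hexahydronaphthalen-2-olate (not isolated) | CC(C)(C)[Si](C)(C)OC/C=C(\C)CC[C@@H]1C(C)=CC[C@@H]2C(C)=C([O-])CC[C@@]12C.[Li+] | intermediate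
15 | (4aS,5R,8aS)-5-[(3E)-5-{[tert-butyl(dimethyl)silyl]oxy}-3-methylpent-3-en-1-yl]-1,1,4a,6-tetramethyl-3,4,4a,5,8,8a-hexahydronaphthalen-2(1H)-one | CC(C)(C)[Si](C)(C)OC/C=C(\C)CC[C@@H]1C(C)=CC[C@@H]2C(C)(C)C(=O)CC[C@@]12C | intermediate
16 | (2S,4aS,5R,8aS)-5-[(3E)-5-{[tert-butyl(dimethyl)silyl]oxy}-3-methylpent-3-en-1-yl]-1,1,4a,6-tetramethyl-1,2,3,4,4a,5,8,8a-octahydronaphthalen-2-ol | CC(C)(C)[Si](C)(C)OC/C=C(\C)CC[C@@H]1C(C)=CC[C@@H]2C(C)(C)[C@@H](O)CC[C@@]12C | intermediate
17 | (2S,4aS,5R,8aS)-5-[(3E)-5-hydroxy-3-methylpent-3-en-1-yl]-1,1,4a,6-tetramethyl-1,2,3,4,4a,5,8,8a-octahydronaphthalen-2-ol | OC/C=C(\C)CC[C@@H]1C(C)=CC[C@@H]2C(C)(C)[C@@H](O)CC[C@@]12C | intermediate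
18 | (3S)-3-methylpentanoic acid | CC[C@H](C)CC(=O)O | starting material
19 | N,N'-dicyclohexyl-O-[(3S)-3-methylpentanoyl]isourea (not isolated) | CC[C@H](C)CC(=O)OC(=NC1CCCCC1)NC1CCCCC1 | intermediate
20 | (2E)-5-[(1R,4aS,6S,8aS)-6-hydroxy-2,5,5,8a-tetramethyl-1,4,4a,5,6,7,8,8a-octahydronaphthalen-1-yl]-3-methylpent-2-en-1-yl (3S)-3-methylpentanoate | CC[C@H](C)CC(=O)OC/C=C(\C)CC[C@@H]1C(C)=CC[C@@H]2C(C)(C)[C@@H](O)CC[C@@]12C | target

**Step count and risks**

Total step count: 14 (steps 1–4 arene branch, steps 5–8 side-chain branch, steps 9–14 common part).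
Longest linear sequence: 10 steps (steps 1–4 then 9–14; the branch through steps 5–8 is equally long).

Steps most likely to fail:

1. Step 9 (Proposed new method). The conjugated diene may leave palladium before the π-allyl is captured, alkylation may occur at the ortho carbon C4, facial discrimination at the phenoxide may be poor, or the base may move the C7=C8 double bond into conjugation.
 - Fallback: it uses documented reaction types only and forms the two bonds in separate operations. It sets out from 5 and 11 and comes back to the route at 12.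
 - Suzuki–Miyaura coupling of 5 with 2-[(E)-2-ethoxyethenyl]-4,4,5,5-tetramethyl-1,3,2-dioxaborolane (Pd(OAc)2, SPhos, K3PO4) should give 3-[(E)-2-ethoxyethenyl]-2,4-dimethylphenol F1.
 - Mild hydrolysis of the enol ether (aq. HCl, THF) should give (3-hydroxy-2,6-dimethylphenyl)acetaldehyde F2.
 - Nozaki–Hiyama–Kishi coupling of F2 with 11 (CrCl2, NiCl2 cat., DMF) forms the C7–C8 bond and should give 3-[(3Z,7E)-9-{[tert-butyl(dimethyl)silyl]oxy}-2-hydroxy-3,7-dimethylnona-3,7-dien-1-yl]-2,4-dimethylphenol F3 as both C7 epimers, which lead to the same π-allyl.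
 - Methyl chloroformate and pyridine should give methyl 3-[(3Z,7E)-9-{[tert-butyl(dimethyl)silyl]oxy}-2-[(methoxycarbonyl)oxy]-3,7-dimethylnona-3,7-dien-1-yl]-2,4-dimethylphenyl carbonate F4.
 - Short treatment with K2CO3 in MeOH at 0 °C cleaves only the aryl carbonate and should give (3Z,7E)-9-{[tert-butyl(dimethyl)silyl]oxy}-1-(3-hydroxy-2,6-dimethylphenyl)-3,7-dimethylnona-3,7-dien-2-yl methyl carbonate F5.
 - F5 is then cyclized by the palladium-catalysed intramolecular allylic dearomatization of a para-substituted phenol (Pd2(dba)3, (R,R)-DACH-phenyl Trost ligand, Li2CO3, MeCN), which forms the C9–C10 bond and gives 12.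

2. Step 11. Electron transfer to the allylic silyl ether may cost the C15 oxygen, the ketone may be over-reduced, or proton exchange of the enolate may lead to methylation at C2.
 - Fallback: it sets out from 13 and comes back to the route at 17.
 - The silyl ether is removed first (Bu4NF, THF) to give (4aS,5R)-5-[(3E)-5-hydroxy-3-methylpent-3-en-1-yl]-1,4a,6-trimethyl-4,4a,5,8-tetrahydronaphthalen-2(3H)-one F6.
 - As its lithium alkoxide the allylic oxygen cannot leave, so Li/NH3 (3.2 equiv Li, t-BuOH) followed by MeI (1.2 equiv, −78 °C) should give (4aS,5R,8aS)-5-[(3E)-5-hydroxy-3-methylpent-3-en-1-yl]-1,1,4a,6-tetramethyl-3,4,4a,5,8,8a-hexahydronaphthalen-2(1H)-one F7.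
 - LiBH(s-Bu)3 (2.5 equiv) then reduces the ketone of F7 to diol 17, so that steps 12 and 13 merge.

3. Step 8. Iodine exchange in the ylide may give the non-iodinated olefin, the aldehyde may enolize, or conversion may stay incomplete.
 - Fallback: it sets out from 10 and comes back to the route at 12.
 - Corey–Fuchs olefination (CBr4, PPh3, CH2Cl2, 0 °C) should give tert-butyl{[(2E)-7,7-dibromo-3-methylhepta-2,6-dien-1-yl]oxy}dimethylsilane F8.
 - n-BuLi (2.1 equiv, THF, −78 °C) followed by MeI should give tert-butyl{[(2E)-3-methyloct-2-en-6-yn-1-yl]oxy}dimethylsilane F9.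
 - Hydrozirconation with excess Cp2Zr(H)Cl (equilibration to the alkenylzirconium at the methyl-bearing carbon) and iodinolysis should give tert-butyl{[(2E,6E)-7-iodo-3-methylocta-2,6-dien-1-yl]oxy}dimethylsilane F10.
 - F10 enters step 9 in place of 11; it gives the same π-allyl and therefore 12.

Further compounds
F1 | step 9 | 3-[(E)-2-ethoxyethenyl]-2,4-dimethylphenol | CCO/C=C/c1c(C)ccc(O)c1C
F2 | step 9 | (3-hydroxy-2,6-dimethylphenyl)acetaldehyde | O=CCc1c(C)ccc(O)c1C
F3 | step 9 | 3-[(3Z,7E)-9-{[tert-butyl(dimethyl)silyl]oxy}-2-hydroxy-3,7-dimethylnona-3,7-dien-1-yl]-2,4-dimethylphenol | Cc1ccc(O)c(C)c1CC(O)/C(C)=C\CC/C(C)=C/CO[Si](C)(C)C(C)(C)C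
F4 | step 9 | methyl 3-[(3Z,7E)-9-{[tert-butyl(dimethyl)silyl]oxy}-2-[(methoxycarbonyl)oxy]-3,7-dimethylnona-3,7-dien-1-yl]-2,4-dimethylphenyl carbonate | COC(=O)Oc1ccc(C)c(CC(OC(=O)OC)/C(C)=C\CC/C(C)=C/CO[Si](C)(C)C(C)(C)C)c1C
F5 | step 9 | (3Z,7E)-9-{[tert-butyl(dimethyl)silyl]oxy}-1-(3-hydroxy-2,6-dimethylphenyl)-3,7-dimethylnona-3,7-dien-2-yl methyl carbonate | COC(=O)OC(Cc1c(C)ccc(O)c1C)/C(C)=C\CC/C(C)=C/CO[Si](C)(C)C(C)(C)C
F6 | step 11 | (4aS,5R)-5-[(3E)-5-hydroxy-3-methylpent-3-en-1-yl]-1,4a,6-trimethyl-4,4a,5,8-tetrahydronaphthalen-2(3H)-one | OC/C=C(\C)CC[C@@H]1C(C)=CCC2=C(C)C(=O)CC[C@@]12C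
F7 | step 11 | (4aS,5R,8aS)-5-[(3E)-5-hydroxy-3-methylpent-3-en-1-yl]-1,1,4a,6-tetramethyl-3,4,4a,5,8,8a-hexahydronaphthalen-2(1H)-one | OC/C=C(\C)CC[C@@H]1C(C)=CC[C@@H]2C(C)(C)C(=O)CC[C@@]12C
F8 | step 8 | tert-butyl{[(2E)-7,7-dibromo-3-methylhepta-2,6-dien-1-yl]oxy}dimethylsilane | BrC(Br)=CCC/C(C)=C/CO[Si](C)(C)C(C)(C)C
F9 | step 8 | tert-butyl{[(2E)-3-methyloct-2-en-6-yn-1-yl]oxy}dimethylsilane | CC#CCC/C(C)=C/CO[Si](C)(C)C(C)(C)C
F10 | step 8 | tert-butyl{[(2E,6E)-7-iodo-3-methylocta-2,6-dien-1-yl]oxy}dimethylsilane | C/C(I)=C\CC/C(C)=C/CO[Si](C)(C)C(C)(C)C
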